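## Retrosynthetic overview

1. The target, (2S)-5,7,3',5'-tetrahydroxy-6,8-diprenylflavanone, comes from its tetra-MOM ether 12 by one mild acidic global deprotection.
2. The C2–aryl bond and the only stereocentre come from a Rh/chiral-diene asymmetric 1,4-addition of arylboronic acid 11 to chromone 7.
3. Chromone 7 comes from acetophenone 5 by enaminone formation with DMF-DMA (which supplies C2) and cyclisation.
4. Acetophenone 5 comes from phloroacetophenone by C,C-diprenylation and bis-MOM protection; boronic acid 11 comes from 5-bromoresorcinol.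
5. Ring order: the A and B benzene rings are purchased; the pyranone C ring is closed as an achiral chromone, then made stereogenic by the conjugate addition.

Assumption: (S,S)-Ph-bod* is assigned as the ligand giving (2S) by analogy with its facial selectivity on cyclohexenone; I could not confirm this sense for chromones from memory, so confirm by CD/chiral HPLC on 12 and switch to (R,R)-Ph-bod* if reversed.

Convention: bases, solvents, catalysts and water are not numbered.

## Route

**Step 1**
Reactants: 1, 2,4,6-trihydroxyacetophenone (phloroacetophenone); 2, prenyl bromide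
Product: 3, 1-[2,4,6-trihydroxy-3,5-bis(3-methylbut-2-en-1-yl)phenyl]ethan-1-one
Conditions: 2 (2.1 equiv), 10% aq KOH, 0 °C → rt; acidify; chromatography (expect about 30–40%)
Reagents that add atoms: prenyl bromide, CC(C)=CCBr (two C5 units)
Why: In aqueous base the phloroglucinol phenolate is C-alkylated (SN2, linear prenyl) at both free ring carbons, the deoxyhumulone-type C-prenylation of acylphloroglucinols.

**Step 2**
Reactants: 3; 4, chloromethyl methyl ether (MOMCl)
Product: 5, 1-[2-hydroxy-4,6-bis(methoxymethoxy)-3,5-bis(3-methylbut-2-en-1-yl)phenyl]ethan-1-one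
Conditions: MOMCl (2.3 equiv), i-Pr2NEt, CH2Cl2, 0 °C → rt
Reagents that add atoms: MOMCl, COCCl (two CH2OCH3 groups)
Why: O-alkylation stops at the bis-ether because the last ortho OH is deactivated by its hydrogen bond to the ketone; 3 is symmetric, so only one bis-MOM isomer forms.

**Step 3**
Reactants: 5; 6, N,N-dimethylformamide dimethyl acetal (DMF-DMA)
Product: 7, 5,7-bis(methoxymethoxy)-6,8-bis(3-methylbut-2-en-1-yl)-4H-chromen-4-one
Conditions: DMF-DMA (3 equiv), toluene, 95 °C; concentrate; then AcOH, toluene, 60 °C
Reagents that add atoms: DMF-DMA, COC(OC)N(C)C (the C2–H carbon)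
Why: Condensation of the methyl ketone gives the (E)-enaminone, and the free ortho phenol then adds and expels Me2NH (enaminone chromone synthesis) under acid too weak to cleave MOM or protonate the prenyl alkenes.

**Step 4**
Reactants: 8, 5-bromoresorcinol (5-bromobenzene-1,3-diol); 4, MOMCl
Product: 9, 1-bromo-3,5-bis(methoxymethoxy)benzene
Conditions: MOMCl (2.5 equiv), i-Pr2NEt, CH2Cl2, 0 °C → rt
Reagents that add atoms: MOMCl, COCCl
Why: Routine phenol O-alkylation gives the protecting group that will be removed together with the A-ring MOM ethers.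

**Step 5**
Reactants: 9; 10, triisopropyl borate
Product: 11, [3,5-bis(methoxymethoxy)phenyl]boronic acid
Conditions: B(Oi-Pr)3 (1.5 equiv), then n-BuLi (1.1 equiv) added at −78 °C (in situ quench), THF/toluene, → rt; sat. aq NH4Cl work-up
Reagents that add atoms: triisopropyl borate, CC(C)OB(OC(C)C)OC(C)C (boron); water, O (the two OH oxygens)
Why: Br/Li exchange is faster than ortho-lithiation, and trapping the aryllithium as it forms prevents migration to the position between the two OMOM groups; the near-neutral hydrolysis keeps the MOM ethers.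

**Step 6**
Reactants: 7; 11 (3 equiv)
Product: 12, (2S)-2-[3,5-bis(methoxymethoxy)phenyl]-5,7-bis(methoxymethoxy)-6,8-bis(3-methylbut-2-en-1-yl)-2,3-dihydro-4H-chromen-4-one
Conditions: [RhCl(C2H4)2]2 (2.5 mol %), (S,S)-Ph-bod* [(1S,4S)-2,5-diphenylbicyclo[2.2.2]octa-2,5-diene] (5.5 mol %), aq KOH (20 mol %), toluene/H2O 10:1, 50 °C
Reagents that add atoms: none beyond reactant 11 (aryl group; H at C3 comes from water)
Why: In this Hayashi–Miyaura asymmetric 1,4-addition the aryl–Rh(diene) species adds to one enantioface of the chromone C2=C3 bond and the Rh enolate is protonated by water before ring-opening, which sets C2 as S under catalyst control.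

**Step 7**
Reactants: 12
Product: 13, (2S)-2-(3,5-dihydroxyphenyl)-5,7-dihydroxy-6,8-bis(3-methylbut-2-en-1-yl)-2,3-dihydro-4H-chromen-4-one (target, CID 26213315)
Conditions: 3 M aq HCl/MeOH (1:5), 40–45 °C, monitored closely; NaHCO3 quench
Reagents that add atoms: none
Why: Acid-catalysed acetal methanolysis removes all four MOM groups, while C2 is not epimerised (flavanone ring-opening needs base) and the prenyl alkenes tolerate brief dilute acid.

## Compound list

1 | 2,4,6-trihydroxyacetophenone | CC(=O)c1c(O)cc(O)cc1O | starting material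
2 | prenyl bromide (1-bromo-3-methylbut-2-ene) | CC(C)=CCBr | starting material
3 | 1-[2,4,6-trihydroxy-3,5-diprenylphenyl]ethanone | CC(=O)c1c(O)c(CC=C(C)C)c(O)c(CC=C(C)C)c1O | intermediate
4 | chloromethyl methyl ether | COCCl | starting material (reagent)
5 | 1-[2-hydroxy-4,6-bis(methoxymethoxy)-3,5-diprenylphenyl]ethanone | CC(=O)c1c(O)c(CC=C(C)C)c(OCOC)c(CC=C(C)C)c1OCOC | intermediate
6 | DMF dimethyl acetal | COC(OC)N(C)C | starting material (reagent)
7 | 5,7-bis(methoxymethoxy)-6,8-diprenyl-4H-chromen-4-one | O=c1ccoc2c(CC=C(C)C)c(OCOC)c(CC=C(C)C)c(OCOC)c12 | intermediate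
8 | 5-bromoresorcinol | Oc1cc(O)cc(Br)c1 | starting material
9 | 1-bromo-3,5-bis(methoxymethoxy)benzene | COCOc1cc(Br)cc(OCOC)c1 | intermediate
10 | triisopropyl borate | CC(C)OB(OC(C)C)OC(C)C | starting material (reagent)
11 | [3,5-bis(methoxymethoxy)phenyl]boronic acid | COCOc1cc(OCOC)cc(B(O)O)c1 | intermediate
12 | (2S)-2-[3,5-bis(MOMO)phenyl]-5,7-bis(MOMO)-6,8-diprenylchroman-4-one | CC(C)=CCc1c(OCOC)c(CC=C(C)C)c2c(c1OCOC)C(=O)C[C@@H](c1cc(OCOC)cc(OCOC)c1)O2 | intermediate
13 | (2S)-2-(3,5-dihydroxyphenyl)-5,7-dihydroxy-6,8-diprenylchroman-4-one | CC(C)=CCc1c(O)c(CC=C(C)C)c2c(c1O)C(=O)C[C@@H](c1cc(O)cc(O)c1)O2 | target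

## Totals

Total step count: 7.
Longest linear sequence: 5 steps (1 → 2 → 3 → 6 → 7); the boronic acid branch is steps 4 → 5.

## Three steps most likely to fail

1. **Step 6, asymmetric 1,4-addition.** The chromone is electron-rich and 5-alkoxy-substituted, so low conversion, protodeboronation, ring-opening or a wrong or weak sense of induction are possible. Fallback: Claisen–Schmidt condensation of 5 with 3,5-bis(methoxymethoxy)benzaldehyde to the 2'-hydroxychalcone, NaOAc-mediated oxa-Michael cyclisation to rac-12, and preparative chiral SFC to isolate (2S)-12 before step 7.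

2. **Step 1, double C-prenylation.** Mono-, O- and gem-diprenylated by-products are expected and the yield is low. Fallback: bis-MOM protect 1 to 2-hydroxy-4,6-bis(methoxymethoxy)acetophenone, di-iodinate at C3/C5 with NIS, and install both prenyl groups by a linear-selective Pd-catalysed Suzuki coupling with prenyl-Bpin, converging on 5.

3. **Step 7, acidic global MOM removal.** The ortho-prenyl phenols can cyclise to dimethylchromans, and the hindered 7-OMOM needs forcing. Fallback: carry TBS ethers instead of MOM on both fragments (steps 2 and 4, with a base-free [Rh(OH)(diene)]2 catalyst in step 6) and unmask at the end with buffered fluoride (Et3N·3HF or TBAF/AcOH), avoiding both strong acid and free base.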